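**Assumption:** carbon labels C1–C15 follow the linear C15 chain of the target (C1 = alkyne CH, C15 = ethyl CH3); the two enantiopure alcohols used as starting materials are taken as inexpensive catalogue chemicals. The target is (6S,7S,9S,10S,12S,13R), i.e. (1S,3R,4S,6S,7S,9S) in bicyclic numbering.

## Retrosynthetic overview

1. Target ⇐ Colvin one-carbon homologation of an (E)-enal ⇐ cross-metathesis of a C6 allyl group.
2. Bridging tetrahydrofuran (O–C9) and C10–Br ⇐ transannular 5-exo bromoetherification of an oxocene carrying the C6 carbinol (second and last ring).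
3. C6 carbinol ⇐ chelation-controlled allylation of an oxocene-2-carbaldehyde; oxocene ⇐ ring-closing metathesis of an acyclic diene ester (first ring).
4. C7–C8 bond and C7 configuration ⇐ Ireland–Claisen [3,3] rearrangement of a glycolate ester of a lactate-series (S)-allylic alcohol (1,3-chirality transfer).
5. C12/C13 ⇐ an (R)-2-hydroxybutanoate: O–H insertion (ether), chelation-controlled allylation (C12–OH), Appel inversion (C12–Br).

## Route

Step 1
Reactants: 1 methyl (2R)-2-hydroxybutanoate; 2 tert-butyl diazoacetate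
Product: 3 methyl (2R)-2-(2-tert-butoxy-2-oxoethoxy)butanoate
Conditions: Rh2(OAc)4 (1 mol %), CH2Cl2, rt, slow addition of 2
Reagents that add atoms: tert-butyl diazoacetate CC(C)(C)OC(=O)C=[N+]=[N-]
Why: Rh-carbenoid O–H insertion forms the C13–O–CH2 ether under neutral conditions, so the C13 stereocentre bought in 1 is not epimerised.

Step 2
Reactants: 3 methyl (2R)-2-(2-tert-butoxy-2-oxoethoxy)butanoate
Product: 4 tert-butyl 2-{[(2R)-1-oxobutan-2-yl]oxy}acetate
Conditions: i-Bu2AlH (1.1 equiv), CH2Cl2, −78 °C; aq. Rochelle salt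
Reagents that add atoms: none
Why: Partial ester reduction: the α-alkoxy methyl ester gives a stable aluminium hemiacetal at −78 °C while the hindered tert-butyl ester is left untouched.

Step 3
Reactants: 4 tert-butyl 2-{[(2R)-1-oxobutan-2-yl]oxy}acetate; 5 allyltributylstannane
Product: 6 tert-butyl 2-{[(3R,4R)-4-hydroxyhept-6-en-3-yl]oxy}acetate
Conditions: MgBr2·OEt2 (2.5 equiv), CH2Cl2, −78 °C; then 5, −78 → −20 °C
Reagents that add atoms: allyltributylstannane C=CC[Sn](CCCC)(CCCC)CCCC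
Why: Keck-type chelation-controlled allylation: Mg bridges the aldehyde and α-ether oxygens and the allyl group adds anti to the ethyl group, giving the 12,13-syn (12R) alcohol.

Step 4
Reactants: 6 tert-butyl 2-{[(3R,4R)-4-hydroxyhept-6-en-3-yl]oxy}acetate; 7 carbon tetrabromide
Product: 8 tert-butyl 2-{[(3R,4S)-4-bromohept-6-en-3-yl]oxy}acetate
Conditions: CBr4, P(n-Oct)3, toluene, 60–70 °C
Reagents that add atoms: carbon tetrabromide BrC(Br)(Br)Br
Why: Appel bromination: bromide displaces the oxyphosphonium group by SN2, inverting C12 to the (S)-bromide of the target.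

Step 5
Reactants: 8 tert-butyl 2-{[(3R,4S)-4-bromohept-6-en-3-yl]oxy}acetate
Product: 9 2-{[(3R,4S)-4-bromohept-6-en-3-yl]oxy}acetic acid
Conditions: CF3CO2H–CH2Cl2 (1:3), 0 °C → rt
Reagents that add atoms: none
Why: Acidolysis of the tert-butyl ester (loss of isobutene) frees the glycolic acid without affecting the secondary bromide or the alkene.

Step 6
Reactants: 9 2-{[(3R,4S)-4-bromohept-6-en-3-yl]oxy}acetic acid; 10 (2S)-but-3-en-2-ol
Product: 11 (2S)-but-3-en-2-yl 2-{[(3R,4S)-4-bromohept-6-en-3-yl]oxy}acetate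
Conditions: DCC, DMAP (cat.), CH2Cl2, 0 °C → rt
Reagents that add atoms: (2S)-but-3-en-2-ol C[C@H](O)C=C
Why: Steglich esterification acylates the allylic alcohol at oxygen, so its carbinol stereocentre is retained.

Step 7
Reactants: 11 (2S)-but-3-en-2-yl 2-{[(3R,4S)-4-bromohept-6-en-3-yl]oxy}acetate; 12 chlorotrimethylsilane; 13 (trimethylsilyl)diazomethane
Product: 17 methyl (2S,4E)-2-{[(3R,4S)-4-bromohept-6-en-3-yl]oxy}hex-4-enoate, via silyl ketene acetal 14 (not isolated), via trimethylsilyl ester 15 (not isolated), via carboxylic acid 16 (not isolated)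
Conditions: LiN(SiMe3)2, Me3SiCl, THF, −78 °C → rt; then MeOH, rt; then Me3SiCHN2, toluene–MeOH, 0 °C
Reagents that add atoms: chlorotrimethylsilane C[Si](C)(C)Cl (silyl group stays in 14 and 15 only); (trimethylsilyl)diazomethane C[Si](C)(C)C=[N+]=[N-] (gives the ester methyl carbon)
Why: Ireland–Claisen [3,3]-sigmatropic rearrangement: the Li-chelated (Z)-silyl ketene acetal reacts through a chair with the carbinol methyl equatorial, so the (S)-carbinol of 10 is transferred to C7 (S) as the C7–C8 bond and an (E)-alkene form; the acid is methylated in the same flask.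

Step 8
Reactants: 17 methyl (2S,4E)-2-{[(3R,4S)-4-bromohept-6-en-3-yl]oxy}hex-4-enoate
Product: 18 methyl (2S,4Z,7S,8R)-7-bromo-8-ethyl-3,6,7,8-tetrahydro-2H-oxocine-2-carboxylate
Conditions: second-generation Grubbs catalyst RuCl2(=CHPh)(H2IMes)(PCy3) (5–10 mol %), CH2Cl2 (2 mM), 40 °C
Reagents that add atoms: none
Why: Ring-closing metathesis joins C9 to C10 with loss of propene (which carries away the spent carbinol carbon of 10); the eight-membered ring enforces the (Z)-alkene.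

Step 9
Reactants: 18 methyl (2S,4Z,7S,8R)-7-bromo-8-ethyl-3,6,7,8-tetrahydro-2H-oxocine-2-carboxylate
Product: 19 (2S,4Z,7S,8R)-7-bromo-8-ethyl-3,6,7,8-tetrahydro-2H-oxocine-2-carbaldehyde
Conditions: i-Bu2AlH (1.1 equiv), CH2Cl2, −78 °C; aq. Rochelle salt
Reagents that add atoms: none
Why: Partial reduction of the α-alkoxy ester through its stable aluminium hemiacetal gives the aldehyde, which is used at once so C7 does not epimerise.

Step 10
Reactants: 19 (2S,4Z,7S,8R)-7-bromo-8-ethyl-3,6,7,8-tetrahydro-2H-oxocine-2-carbaldehyde; 5 allyltributylstannane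
Product: 20 (1S)-1-[(2S,4Z,7S,8R)-7-bromo-8-ethyl-3,6,7,8-tetrahydro-2H-oxocin-2-yl]but-3-en-1-ol
Conditions: MgBr2·OEt2 (3 equiv), CH2Cl2, −78 °C; then 5, −78 → −40 °C
Reagents that add atoms: allyltributylstannane C=CC[Sn](CCCC)(CCCC)CCCC
Why: Cram-chelate allylation: Mg bridges the aldehyde and ring-ether oxygens and the allyl group adds anti to C8, giving the 6,7-syn (6S) alcohol.

Step 11
Reactants: 20 (1S)-1-[(2S,4Z,7S,8R)-7-bromo-8-ethyl-3,6,7,8-tetrahydro-2H-oxocin-2-yl]but-3-en-1-ol; 21 N-bromosuccinimide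
Product: 22 (1S,3R,4S,6S,7S,9S)-4,6-dibromo-3-ethyl-9-(prop-2-en-1-yl)-2,8-dioxabicyclo[5.2.1]decane
Conditions: NBS (1.1 equiv), CH2Cl2, 0 °C, dark
Reagents that add atoms: N-bromosuccinimide O=C1CCC(=O)N1Br
Why: Transannular bromoetherification: the electron-rich ring alkene forms the bromonium ion and the C6 hydroxyl attacks C9 in a 5-exo anti opening; the cis bridge fixes C9 (S) and anti addition to the (Z)-alkene fixes C10 (S).

Step 12
Reactants: 22 (1S,3R,4S,6S,7S,9S)-4,6-dibromo-3-ethyl-9-(prop-2-en-1-yl)-2,8-dioxabicyclo[5.2.1]decane; 23 (2E)-but-2-enal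
Product: 24 (2E)-4-[(1S,3R,4S,6S,7S,9S)-4,6-dibromo-3-ethyl-2,8-dioxabicyclo[5.2.1]decan-9-yl]but-2-enal
Conditions: 23 (10 equiv), second-generation Hoveyda–Grubbs catalyst RuCl2(=CH-C6H4-2-O-i-Pr)(H2IMes) (5 mol %), CH2Cl2, 40 °C
Reagents that add atoms: (2E)-but-2-enal C/C=C/C=O
Why: Olefin cross-metathesis of the terminal alkene with crotonaldehyde gives the conjugated (E)-enal under thermodynamic control, with propene lost.

Step 13
Reactants: 24 (2E)-4-[(1S,3R,4S,6S,7S,9S)-4,6-dibromo-3-ethyl-2,8-dioxabicyclo[5.2.1]decan-9-yl]but-2-enal; 13 (trimethylsilyl)diazomethane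
Product: 25 (1S,3R,4S,6S,7S,9S)-4,6-dibromo-3-ethyl-9-[(2E)-pent-2-en-4-yn-1-yl]-2,8-dioxabicyclo[5.2.1]decane
Conditions: Me3SiCHN2, LiN(i-Pr)2, THF, −78 °C (pre-formed anion); then 24, −78 → 0 °C
Reagents that add atoms: (trimethylsilyl)diazomethane C[Si](C)(C)C=[N+]=[N-]
Why: Colvin rearrangement: addition, Peterson-type elimination and 1,2-hydrogen shift of the alkylidene carbene turn the aldehyde into the terminal alkyne, leaving the (E)-alkene and both secondary bromides intact at low temperature.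

## Compound list

1 | methyl (2R)-2-hydroxybutanoate | CC[C@@H](O)C(=O)OC | starting material
2 | tert-butyl diazoacetate | CC(C)(C)OC(=O)C=[N+]=[N-] | starting material
3 | methyl (2R)-2-(2-tert-butoxy-2-oxoethoxy)butanoate | CC[C@@H](OCC(=O)OC(C)(C)C)C(=O)OC | intermediate
4 | tert-butyl 2-{[(2R)-1-oxobutan-2-yl]oxy}acetate | CC[C@@H](OCC(=O)OC(C)(C)C)C=O | intermediate
5 | allyltributylstannane | C=CC[Sn](CCCC)(CCCC)CCCC | starting material
6 | tert-butyl 2-{[(3R,4R)-4-hydroxyhept-6-en-3-yl]oxy}acetate | CC[C@@H](OCC(=O)OC(C)(C)C)[C@H](O)CC=C | intermediate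
7 | carbon tetrabromide | BrC(Br)(Br)Br | starting material
8 | tert-butyl 2-{[(3R,4S)-4-bromohept-6-en-3-yl]oxy}acetate | CC[C@@H](OCC(=O)OC(C)(C)C)[C@@H](Br)CC=C | intermediate
9 | 2-{[(3R,4S)-4-bromohept-6-en-3-yl]oxy}acetic acid | CC[C@@H](OCC(=O)O)[C@@H](Br)CC=C | intermediate
10 | (2S)-but-3-en-2-ol | C[C@H](O)C=C | starting material
11 | (2S)-but-3-en-2-yl 2-{[(3R,4S)-4-bromohept-6-en-3-yl]oxy}acetate | CC[C@@H](OCC(=O)O[C@@H](C)C=C)[C@@H](Br)CC=C | intermediate
12 | chlorotrimethylsilane | C[Si](C)(C)Cl | starting material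
13 | (trimethylsilyl)diazomethane | C[Si](C)(C)C=[N+]=[N-] | starting material
14 | (Z)-trimethylsilyl ketene acetal of 11: {[(1Z)-2-{[(3R,4S)-4-bromohept-6-en-3-yl]oxy}-1-{[(2S)-but-3-en-2-yl]oxy}ethenyl]oxy}trimethylsilane | CC[C@@H](O/C=C(\O[Si](C)(C)C)O[C@@H](C)C=C)[C@@H](Br)CC=C | intermediate
15 | trimethylsilyl (2S,4E)-2-{[(3R,4S)-4-bromohept-6-en-3-yl]oxy}hex-4-enoate | CC[C@@H](O[C@@H](C/C=C/C)C(=O)O[Si](C)(C)C)[C@@H](Br)CC=C | intermediate
16 | (2S,4E)-2-{[(3R,4S)-4-bromohept-6-en-3-yl]oxy}hex-4-enoic acid | CC[C@@H](O[C@@H](C/C=C/C)C(=O)O)[C@@H](Br)CC=C | intermediate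
17 | methyl (2S,4E)-2-{[(3R,4S)-4-bromohept-6-en-3-yl]oxy}hex-4-enoate | CC[C@@H](O[C@@H](C/C=C/C)C(=O)OC)[C@@H](Br)CC=C | intermediate
18 | methyl (2S,4Z,7S,8R)-7-bromo-8-ethyl-3,6,7,8-tetrahydro-2H-oxocine-2-carboxylate | CC[C@H]1O[C@H](C(=O)OC)C/C=C\C[C@@H]1Br | intermediate
19 | (2S,4Z,7S,8R)-7-bromo-8-ethyl-3,6,7,8-tetrahydro-2H-oxocine-2-carbaldehyde | CC[C@H]1O[C@H](C=O)C/C=C\C[C@@H]1Br | intermediate
20 | (1S)-1-[(2S,4Z,7S,8R)-7-bromo-8-ethyl-3,6,7,8-tetrahydro-2H-oxocin-2-yl]but-3-en-1-ol | CC[C@H]1O[C@H]([C@@H](O)CC=C)C/C=C\C[C@@H]1Br | intermediate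
21 | N-bromosuccinimide | O=C1CCC(=O)N1Br | starting material
22 | (1S,3R,4S,6S,7S,9S)-4,6-dibromo-3-ethyl-9-(prop-2-en-1-yl)-2,8-dioxabicyclo[5.2.1]decane | C=CC[C@@H]1O[C@H]2C[C@@H]1O[C@H](CC)[C@@H](Br)C[C@@H]2Br | intermediate
23 | (2E)-but-2-enal (crotonaldehyde) | C/C=C/C=O | starting material
24 | (2E)-4-[(1S,3R,4S,6S,7S,9S)-4,6-dibromo-3-ethyl-2,8-dioxabicyclo[5.2.1]decan-9-yl]but-2-enal | O=C/C=C/C[C@@H]1O[C@H]2C[C@@H]1O[C@H](CC)[C@@H](Br)C[C@@H]2Br | intermediate
25 | (1S,3R,4S,6S,7S,9S)-4,6-dibromo-3-ethyl-9-[(2E)-pent-2-en-4-yn-1-yl]-2,8-dioxabicyclo[5.2.1]decane | C#C/C=C/C[C@@H]1O[C@H]2C[C@@H]1O[C@H](CC)[C@@H](Br)C[C@@H]2Br | target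

## Step count and risks

Total steps: 13. Longest linear sequence: 13 (from 1 to 25).

The three steps most likely to fail:

**Step 8 (ring-closing metathesis).** The ester diene may be too poorly pre-organised for eight-membered ring closure and oligomerise instead. The fallback cyclises at the alcohol oxidation level, where both ether carbons carry a vicinal C–heteroatom bond. It sets out from 17: LiBH4 in THF at 0 °C gives (2S,4E)-2-{[(3R,4S)-4-bromohept-6-en-3-yl]oxy}hex-4-en-1-ol F1. Ac2O, pyridine and DMAP give (2S,4E)-2-{[(3R,4S)-4-bromohept-6-en-3-yl]oxy}hex-4-en-1-yl acetate F2. Ring-closing metathesis with the same catalyst at 2 mM gives [(2S,4Z,7S,8R)-7-bromo-8-ethyl-3,6,7,8-tetrahydro-2H-oxocin-2-yl]methyl acetate F3. K2CO3 in MeOH at 0 °C gives [(2S,4Z,7S,8R)-7-bromo-8-ethyl-3,6,7,8-tetrahydro-2H-oxocin-2-yl]methanol F4. Dess–Martin oxidation (NaHCO3, CH2Cl2) comes back to the route at 19.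

**Step 10 (C6 allylation).** Chelation through the hindered ring-ether oxygen may give a poor diastereomer ratio. The fallback sets C6 by ketone reduction instead of by addition. It sets out from 19: allylmagnesium bromide in THF at −78 °C gives 20 mixed with its C6 epimer (1R)-1-[(2S,4Z,7S,8R)-7-bromo-8-ethyl-3,6,7,8-tetrahydro-2H-oxocin-2-yl]but-3-en-1-ol F5. Dess–Martin oxidation of the mixture gives 1-[(2S,4Z,7S,8R)-7-bromo-8-ethyl-3,6,7,8-tetrahydro-2H-oxocin-2-yl]but-3-en-1-one F6. LiBH(s-Bu)3 in THF at −78 °C reduces it under Felkin–Anh control (hydride anti to the ring C–O bond) and comes back to the route at 20.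

**Step 11 (bromoetherification).** The side-chain terminal alkene may compete for the bromonium source, and the ring oxygen may capture the bromonium ion transannularly. The fallback removes the first of these by reordering: the side-chain alkene is made electron-poor before the bromonium step. It sets out from 20: cross-metathesis with 23 (second-generation Hoveyda–Grubbs catalyst, CH2Cl2, 40 °C) gives (2E,5S)-5-[(2S,4Z,7S,8R)-7-bromo-8-ethyl-3,6,7,8-tetrahydro-2H-oxocin-2-yl]-5-hydroxypent-2-enal F7. NBS in CH2Cl2 at 0 °C then closes the tetrahydrofuran and comes back to the route at 24.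

## Further compounds

F1 | step 8 | (2S,4E)-2-{[(3R,4S)-4-bromohept-6-en-3-yl]oxy}hex-4-en-1-ol | CC[C@@H](O[C@@H](C/C=C/C)CO)[C@@H](Br)CC=C
F2 | step 8 | (2S,4E)-2-{[(3R,4S)-4-bromohept-6-en-3-yl]oxy}hex-4-en-1-yl acetate | CC[C@@H](O[C@@H](C/C=C/C)COC(C)=O)[C@@H](Br)CC=C
F3 | step 8 | [(2S,4Z,7S,8R)-7-bromo-8-ethyl-3,6,7,8-tetrahydro-2H-oxocin-2-yl]methyl acetate | CC[C@H]1O[C@H](COC(C)=O)C/C=C\C[C@@H]1Br
F4 | step 8 | [(2S,4Z,7S,8R)-7-bromo-8-ethyl-3,6,7,8-tetrahydro-2H-oxocin-2-yl]methanol | CC[C@H]1O[C@H](CO)C/C=C\C[C@@H]1Br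
F5 | step 10 | (1R)-1-[(2S,4Z,7S,8R)-7-bromo-8-ethyl-3,6,7,8-tetrahydro-2H-oxocin-2-yl]but-3-en-1-ol | CC[C@H]1O[C@H]([C@H](O)CC=C)C/C=C\C[C@@H]1Br
F6 | step 10 | 1-[(2S,4Z,7S,8R)-7-bromo-8-ethyl-3,6,7,8-tetrahydro-2H-oxocin-2-yl]but-3-en-1-one | CC[C@H]1O[C@H](C(=O)CC=C)C/C=C\C[C@@H]1Br
F7 | step 11 | (2E,5S)-5-[(2S,4Z,7S,8R)-7-bromo-8-ethyl-3,6,7,8-tetrahydro-2H-oxocin-2-yl]-5-hydroxypent-2-enal | CC[C@H]1O[C@H]([C@@H](O)C/C=C/C=O)C/C=C\C[C@@H]1Br
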